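**Plan**
1. Retrosynthesis: furanone ring C is cut at C18–C19 and at O–C16, both leading back to CO2 and a (Z)-γ-chloro alkenyl iodide. Further cuts are C17–C25 and C18–I (alkyne carbometalation), C13=C14 (Wittig) and C12–C13 (acylation of a C12 organolithium).
2. Forward: rings A and B (C1–C12) come ready-made from (+)-sclareolide. C13/C24 are added as a Weinreb amide, C14–C18 by Wittig olefination, C25 by carbomagnesiation, and C19 by CO2, which closes ring C before the final desilylation.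
3. Stereochemistry: C5 and C10 come from sclareolide. The C13=C14 geometry comes from the Z-selective Wittig reaction of an α-silyloxy ketone, and the C17=C18 geometry from the chelate of an anti-carbomagnesiation. C16 comes from a Noyori transfer hydrogenation and is carried through two SN2 inversions (Appel chlorination, then lactonisation).
4. Enabling feature: in ring C the ring oxygen sits on the allylic carbon C16 and the carbonyl carbon C19 on C18, cis to C16 across C17=C18. A carboxylate generated on C18 can therefore only reach C16, so one CO2 molecule joined to C18 and C16 builds the ring and fixes C16 in one operation.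

Key step: step 15

Remark (naming): Bic = (4aS,8aS)-2,5,5,8a-tetramethyl-3,4,4a,5,6,7,8,8a-octahydronaphthalen-1-yl (rings A and B with the C8=C9 double bond); TBS = tert-butyldimethylsilyl; TMS = trimethylsilyl. Carbon numbers follow the luffarin skeleton: side chain C11–C19 from C9, C24 the hydroxymethyl carbon on C13, C25 that on C17, C16 the stereocentre of ring C, C19 its carbonyl carbon.
Remark (assumptions): 18 is drawn as the open isopropoxysilane; if silicon closes onto the C16 oxygen (oxasilolane), step 12 should oxidise it to the same triol. Compound 5 and (chloromethyl)dimethyl(propan-2-yloxy)silane are taken as catalogue chemicals.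

Step 1
Reactants: 1 (+)-sclareolide
Product: 2 methyl 2-Bic-acetate
Conditions: conc. H2SO4, MeOH, reflux
Reagents that add atoms: methanol, CO
Why: Acid-catalysed lactone methanolysis followed by E1 dehydration of the tertiary C8 alcohol should, under these equilibrating conditions, settle on the tetrasubstituted C8=C9 alkene as the thermodynamic isomer, with C5 and C10 untouched.

Step 2
Reactants: 2 methyl 2-Bic-acetate
Product: 3 2-Bic-ethan-1-ol
Conditions: LiAlH4, THF, 0 °C
Reagents that add atoms: none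
Why: Hydride reduction of the ester to the primary alcohol; the isolated tetrasubstituted alkene is inert to LiAlH4.

Step 3
Reactants: 3 2-Bic-ethan-1-ol
Product: 4 1-iodo-2-Bic-ethane
Conditions: I2, PPh3, imidazole, CH2Cl2, 0 °C to rt
Reagents that add atoms: iodine, II
Why: Appel-type iodination, in which iodide displaces the alkoxyphosphonium group of the primary alcohol by SN2.

Step 4
Reactants: 4 1-iodo-2-Bic-ethane; 5 2-[(tert-butyldimethylsilyl)oxy]-N-methoxy-N-methylacetamide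
Product: 7 1-[(tert-butyldimethylsilyl)oxy]-4-Bic-butan-2-one, via alkyllithium 6 (not isolated)
Conditions: t-BuLi (2.1 equiv), Et2O/pentane, −78 °C; then 5, −78 to 0 °C; H2O
Reagents that add atoms: none
Why: Iodine–lithium exchange followed by a Weinreb ketone synthesis, in which the chelated tetrahedral adduct prevents over-addition and releases the α-silyloxy ketone on work-up.

Step 5
Reactants: 8 3-bromopropanoyl chloride; 9 bis(trimethylsilyl)acetylene
Product: 10 5-bromo-1-(trimethylsilyl)pent-1-yn-3-one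
Conditions: AlCl3, CH2Cl2, 0 °C
Reagents that add atoms: none
Why: Friedel–Crafts-type acyldesilylation of the bis-silylalkyne by the acylium ion gives the ynone with one silyl group retained.

Step 6
Reactants: 10 5-bromo-1-(trimethylsilyl)pent-1-yn-3-one
Product: 11 (3R)-5-bromo-1-(trimethylsilyl)pent-1-yn-3-ol
Conditions: Ru[(R,R)-TsNCHPhCHPhNH](η6-p-cymene) (1 mol %), 2-propanol, rt
Reagents that add atoms: none
Why: Noyori asymmetric transfer hydrogenation of an alkynyl ketone, in which the alkynyl group takes the role of the aryl group of aryl ketones, so the (R,R)-catalyst should give the (3R)-carbinol that becomes C16.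

Step 7
Reactants: 11 (3R)-5-bromo-1-(trimethylsilyl)pent-1-yn-3-ol
Product: 12 (3R)-5-bromo-3-[(tert-butyldimethylsilyl)oxy]-1-(trimethylsilyl)pent-1-yne
Conditions: TBSOTf, 2,6-lutidine, CH2Cl2, −78 °C
Reagents that add atoms: tert-butyldimethylsilyl trifluoromethanesulfonate, CC(C)(C)[Si](C)(C)OS(=O)(=O)C(F)(F)F
Why: Silylation of the secondary alcohol with a silyl triflate is fast enough at low temperature that the primary bromide is not touched.

Step 8
Reactants: 12 (3R)-5-bromo-3-[(tert-butyldimethylsilyl)oxy]-1-(trimethylsilyl)pent-1-yne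
Product: 13 [(3R)-3-[(tert-butyldimethylsilyl)oxy]-5-(trimethylsilyl)pent-4-yn-1-yl]triphenylphosphonium bromide
Conditions: PPh3, MeCN, reflux
Reagents that add atoms: triphenylphosphine, c1ccc(cc1)P(c1ccccc1)c1ccccc1
Why: SN2 quaternisation of triphenylphosphine by the primary bromide gives the phosphonium salt, with the stereocentre two carbons away from the reacting carbon.

Step 9
Reactants: 7 1-[(tert-butyldimethylsilyl)oxy]-4-Bic-butan-2-one; 13 [(3R)-3-[(tert-butyldimethylsilyl)oxy]-5-(trimethylsilyl)pent-4-yn-1-yl]triphenylphosphonium bromide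
Product: 15 (2Z,5R)-1,5-bis[(tert-butyldimethylsilyl)oxy]-2-(2-Bic-ethyl)-7-(trimethylsilyl)hept-2-en-6-yne, via ylide 14 (not isolated)
Conditions: 13, KN(SiMe3)2, THF, −78 °C; then 7, −78 °C to rt
Reagents that add atoms: none
Why: Wittig olefination of an α-alkoxy ketone with a non-stabilised ylide, a combination known to give the Z-trisubstituted allylic ether (oxymethyl group cis to the new chain), which sets the C13=C14 geometry.

Step 10
Reactants: 15 (2Z,5R)-1,5-bis[(tert-butyldimethylsilyl)oxy]-2-(2-Bic-ethyl)-7-(trimethylsilyl)hept-2-en-6-yne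
Product: 16 (2Z,5R)-2-(2-Bic-ethyl)hept-2-en-6-yne-1,5-diol
Conditions: Bu4NF, THF, 0 °C to rt
Reagents that add atoms: none
Why: Fluoride-induced desilylation removes both silyl ethers and the alkynyl silyl group, freeing the propargylic C16 hydroxyl that directs the next step.

Step 11
Reactants: 16 (2Z,5R)-2-(2-Bic-ethyl)hept-2-en-6-yne-1,5-diol
Product: 18 (2Z,5R,6E)-6-{[dimethyl(propan-2-yloxy)silyl]methyl}-7-iodo-2-(2-Bic-ethyl)hepta-2,6-diene-1,5-diol, via alkenylmagnesium 17 (not isolated)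
Conditions: (i-PrO)Me2SiCH2MgCl [from (i-PrO)Me2SiCH2Cl and Mg, THF] (5 equiv), CuI (20 mol %), Et2O/THF, −10 °C to rt; then I2, THF, −78 °C
Reagents that add atoms: [dimethyl(propan-2-yloxy)silyl]methylmagnesium chloride, CC(C)O[Si](C)(C)C[Mg]Cl; iodine, II
Why: CuI-catalysed, alkoxide-directed anti-carbomagnesiation of the propargylic alcohol puts the silylmethyl group on C17 and magnesium on C18 inside a five-membered chelate with the C16 alkoxide, so iodinolysis with retention should give the alkenyl iodide with iodine cis to C16.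

Step 12
Reactants: 18 (2Z,5R,6E)-6-{[dimethyl(propan-2-yloxy)silyl]methyl}-7-iodo-2-(2-Bic-ethyl)hepta-2,6-diene-1,5-diol
Product: 19 (2Z,5R,6Z)-6-(hydroxymethyl)-7-iodo-2-(2-Bic-ethyl)hepta-2,6-diene-1,5-diol
Conditions: KF, KHCO3, 30% H2O2, THF/MeOH, rt
Reagents that add atoms: hydrogen peroxide, OO
Why: Tamao oxidation converts the alkoxysilyl C–Si bond into C–OH with retention and without allylic shift, unveiling the C25 hydroxymethyl group while the alkenyl iodide and the alkenes stay intact.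

Step 13
Reactants: 19 (2Z,5R,6Z)-6-(hydroxymethyl)-7-iodo-2-(2-Bic-ethyl)hepta-2,6-diene-1,5-diol
Product: 20 (1Z,3R,5Z)-7-[(tert-butyldimethylsilyl)oxy]-2-{[(tert-butyldimethylsilyl)oxy]methyl}-1-iodo-6-(2-Bic-ethyl)hepta-1,5-dien-3-ol
Conditions: TBSCl (2.2 equiv), imidazole, CH2Cl2, −20 to 0 °C
Reagents that add atoms: tert-butyl(chloro)dimethylsilane, CC(C)(C)[Si](C)(C)Cl
Why: Selective silylation should take the two primary allylic alcohols (C24, C25) and leave the hindered secondary C16 alcohol next to the fully substituted C17.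

Step 14
Reactants: 20 (1Z,3R,5Z)-7-[(tert-butyldimethylsilyl)oxy]-2-{[(tert-butyldimethylsilyl)oxy]methyl}-1-iodo-6-(2-Bic-ethyl)hepta-1,5-dien-3-ol
Product: 21 (2Z,5S,6Z)-1-[(tert-butyldimethylsilyl)oxy]-6-{[(tert-butyldimethylsilyl)oxy]methyl}-5-chloro-7-iodo-2-(2-Bic-ethyl)hepta-2,6-diene
Conditions: PPh3, hexachloroacetone, CH2Cl2, −20 to 0 °C; used at once
Reagents that add atoms: hexachloroacetone, ClC(Cl)(Cl)C(=O)C(Cl)(Cl)Cl
Why: Appel-type chlorination under neutral conditions, in which chloride displaces the alkoxyphosphonium group by SN2 with inversion to give the (16S)-chloride, the iodine-bearing C18 terminus disfavouring the SN2' path.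

Step 15
Reactants: 21 (2Z,5S,6Z)-1-[(tert-butyldimethylsilyl)oxy]-6-{[(tert-butyldimethylsilyl)oxy]methyl}-5-chloro-7-iodo-2-(2-Bic-ethyl)hepta-2,6-diene
Product: 24 (5R)-4-{[(tert-butyldimethylsilyl)oxy]methyl}-5-[(2Z)-3-{[(tert-butyldimethylsilyl)oxy]methyl}-5-Bic-pent-2-en-1-yl]furan-2(5H)-one, via alkenyllithium 22 (not isolated), via lithium carboxylate 23 (not isolated)
Conditions: t-BuLi (2.05 equiv), THF/Et2O/pentane (4:1:1), −100 °C; CO2 (gas, excess), −100 to −20 °C; then DMPU, 45 °C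
Reagents that add atoms: carbon dioxide, O=C=O
Why: Iodine–lithium exchange (retentive at the sp2 carbon) should give alkenyllithium 22 faster than t-BuLi can touch the allylic chloride, CO2 then adds to give the lithium (Z)-4-chloroalk-2-enoate 23, and on warming a carboxylate oxygen displaces chloride at C16 from the face opposite the leaving group. The closest known reaction types are the carboxylation of alkenyllithiums with CO2 and the lactonisation of γ-halo carboxylates, here run in one flask. Ring C closes in the 5-exo-tet mode. The C16 stereocentre is controlled by SN2 inversion of the (16S)-chloride, which returns the oxygen to the face it occupied in the (16R)-carbinol set by the transfer hydrogenation. The step needs O-alkylation at C16 only and no ionisation: the C17=C18 geometry holds the carboxylate cis to C16 so that only the five-membered ring can form (C25 lies trans and carries no leaving group), the electron-poor C18 substituent disfavours an allyl cation, and the intramolecular closure should outpace attack by the liberated iodide and E2 loss of HCl towards C15.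

Step 16
Reactants: 24 (5R)-4-{[(tert-butyldimethylsilyl)oxy]methyl}-5-[(2Z)-3-{[(tert-butyldimethylsilyl)oxy]methyl}-5-Bic-pent-2-en-1-yl]furan-2(5H)-one
Product: 25 16-epi-luffarin L
Conditions: HF·pyridine, pyridine/THF, 0 °C to rt
Reagents that add atoms: none
Why: Acidic fluoride desilylation frees both primary alcohols under non-basic conditions, so the base-labile γ-stereocentre C16 of the butenolide is not epimerised.

**Compound list**
1 | (+)-sclareolide [(3aR,5aS,9aS,9bR)-3a,6,6,9a-tetramethyldecahydronaphtho[2,1-b]furan-2(1H)-one] | C[C@@]12CC[C@H]3C(C)(C)CCC[C@]3(C)[C@H]1CC(=O)O2 | starting material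
2 | methyl 2-Bic-acetate | CC1=C(CC(=O)OC)[C@@]2(C)CCCC(C)(C)[C@@H]2CC1 | intermediate
3 | 2-Bic-ethan-1-ol | CC1=C(CCO)[C@@]2(C)CCCC(C)(C)[C@@H]2CC1 | intermediate
4 | 1-iodo-2-Bic-ethane | CC1=C(CCI)[C@@]2(C)CCCC(C)(C)[C@@H]2CC1 | intermediate
5 | 2-[(tert-butyldimethylsilyl)oxy]-N-methoxy-N-methylacetamide | CON(C)C(=O)CO[Si](C)(C)C(C)(C)C | starting material
6 | (2-Bic-ethyl)lithium | CC1=C(CC[Li])[C@@]2(C)CCCC(C)(C)[C@@H]2CC1 | intermediate
7 | 1-[(tert-butyldimethylsilyl)oxy]-4-Bic-butan-2-one | CC1=C(CCC(=O)CO[Si](C)(C)C(C)(C)C)[C@@]2(C)CCCC(C)(C)[C@@H]2CC1 | intermediate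
8 | 3-bromopropanoyl chloride | O=C(Cl)CCBr | starting material
9 | bis(trimethylsilyl)acetylene | C[Si](C)(C)C#C[Si](C)(C)C | starting material
10 | 5-bromo-1-(trimethylsilyl)pent-1-yn-3-one | C[Si](C)(C)C#CC(=O)CCBr | intermediate
11 | (3R)-5-bromo-1-(trimethylsilyl)pent-1-yn-3-ol | C[Si](C)(C)C#C[C@H](O)CCBr | intermediate
12 | (3R)-5-bromo-3-[(tert-butyldimethylsilyl)oxy]-1-(trimethylsilyl)pent-1-yne | C[Si](C)(C)C#C[C@H](O[Si](C)(C)C(C)(C)C)CCBr | intermediate
13 | [(3R)-3-[(tert-butyldimethylsilyl)oxy]-5-(trimethylsilyl)pent-4-yn-1-yl]triphenylphosphonium bromide | C[Si](C)(C)C#C[C@H](O[Si](C)(C)C(C)(C)C)CC[P+](c1ccccc1)(c1ccccc1)c1ccccc1.[Br-] | intermediate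
14 | [(3R)-3-[(tert-butyldimethylsilyl)oxy]-5-(trimethylsilyl)pent-4-yn-1-ylidene]triphenylphosphorane (ylide of 13) | C[Si](C)(C)C#C[C@H](O[Si](C)(C)C(C)(C)C)CC=P(c1ccccc1)(c1ccccc1)c1ccccc1 | intermediate
15 | (2Z,5R)-1,5-bis[(tert-butyldimethylsilyl)oxy]-2-(2-Bic-ethyl)-7-(trimethylsilyl)hept-2-en-6-yne | CC1=C(CC/C(=C/C[C@@H](O[Si](C)(C)C(C)(C)C)C#C[Si](C)(C)C)CO[Si](C)(C)C(C)(C)C)[C@@]2(C)CCCC(C)(C)[C@@H]2CC1 | intermediate
16 | (2Z,5R)-2-(2-Bic-ethyl)hept-2-en-6-yne-1,5-diol | CC1=C(CC/C(=C/C[C@@H](O)C#C)CO)[C@@]2(C)CCCC(C)(C)[C@@H]2CC1 | intermediate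
17 | C18 alkenylmagnesium chloride of 18, as its C16 and C24 chloromagnesium alkoxides (Mg on C18 cis to C16) | CC1=C(CC/C(=C/C[C@@H](O[Mg]Cl)/C(=C\[Mg]Cl)C[Si](C)(C)OC(C)C)CO[Mg]Cl)[C@@]2(C)CCCC(C)(C)[C@@H]2CC1 | intermediate
18 | (2Z,5R,6E)-6-{[dimethyl(propan-2-yloxy)silyl]methyl}-7-iodo-2-(2-Bic-ethyl)hepta-2,6-diene-1,5-diol | CC1=C(CC/C(=C/C[C@@H](O)/C(=C\I)C[Si](C)(C)OC(C)C)CO)[C@@]2(C)CCCC(C)(C)[C@@H]2CC1 | intermediate
19 | (2Z,5R,6Z)-6-(hydroxymethyl)-7-iodo-2-(2-Bic-ethyl)hepta-2,6-diene-1,5-diol | CC1=C(CC/C(=C/C[C@@H](O)/C(=C\I)CO)CO)[C@@]2(C)CCCC(C)(C)[C@@H]2CC1 | intermediate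
20 | (1Z,3R,5Z)-7-[(tert-butyldimethylsilyl)oxy]-2-{[(tert-butyldimethylsilyl)oxy]methyl}-1-iodo-6-(2-Bic-ethyl)hepta-1,5-dien-3-ol | CC1=C(CC/C(=C/C[C@@H](O)/C(=C\I)CO[Si](C)(C)C(C)(C)C)CO[Si](C)(C)C(C)(C)C)[C@@]2(C)CCCC(C)(C)[C@@H]2CC1 | intermediate
21 | (2Z,5S,6Z)-1-[(tert-butyldimethylsilyl)oxy]-6-{[(tert-butyldimethylsilyl)oxy]methyl}-5-chloro-7-iodo-2-(2-Bic-ethyl)hepta-2,6-diene | CC1=C(CC/C(=C/C[C@H](Cl)/C(=C\I)CO[Si](C)(C)C(C)(C)C)CO[Si](C)(C)C(C)(C)C)[C@@]2(C)CCCC(C)(C)[C@@H]2CC1 | intermediate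
22 | alkenyllithium from 21 (Li in place of I on C18, cis to C16) | CC1=C(CC/C(=C/C[C@H](Cl)/C(=C\[Li])CO[Si](C)(C)C(C)(C)C)CO[Si](C)(C)C(C)(C)C)[C@@]2(C)CCCC(C)(C)[C@@H]2CC1 | intermediate
23 | lithium (2Z,4S,6Z)-8-[(tert-butyldimethylsilyl)oxy]-3-{[(tert-butyldimethylsilyl)oxy]methyl}-4-chloro-7-(2-Bic-ethyl)octa-2,6-dienoate | CC1=C(CC/C(=C/C[C@H](Cl)/C(=C\C(=O)[O-])CO[Si](C)(C)C(C)(C)C)CO[Si](C)(C)C(C)(C)C)[C@@]2(C)CCCC(C)(C)[C@@H]2CC1.[Li+] | intermediate
24 | (5R)-4-{[(tert-butyldimethylsilyl)oxy]methyl}-5-[(2Z)-3-{[(tert-butyldimethylsilyl)oxy]methyl}-5-Bic-pent-2-en-1-yl]furan-2(5H)-one | CC1=C(CC/C(=C/C[C@H]2OC(=O)C=C2CO[Si](C)(C)C(C)(C)C)CO[Si](C)(C)C(C)(C)C)[C@@]2(C)CCCC(C)(C)[C@@H]2CC1 | intermediate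
25 | 16-epi-luffarin L [(5R)-4-(hydroxymethyl)-5-[(2Z)-3-(hydroxymethyl)-5-Bic-pent-2-en-1-yl]furan-2(5H)-one] | CC1=C(CC/C(=C/C[C@H]2OC(=O)C=C2CO)CO)[C@@]2(C)CCCC(C)(C)[C@@H]2CC1 | target

**Step count and risks**
Total step count: 16. Longest linear sequence: 12 steps (steps 1–4 and 9–16) from (+)-sclareolide; the C14–C18 branch (steps 5–8) has 4 steps.

Steps most likely to fail:

1. Step 15. During the exchange, t-BuLi or the alkenyllithium may attack or eliminate the allylic chloride. After carboxylation the C16 configuration may leak through chloride–iodide exchange or ionisation, or E2 loss of HCl towards C15 may outrun ring closure. The fallback sets out from 20 and returns at 24. It is a palladium-catalysed carbonylative lactonisation of the (Z)-γ-hydroxy alkenyl iodide [PdCl2(PPh3)2, CO (1 atm), Et3N, THF, 50 °C]. Oxidative addition, CO insertion and capture of the acylpalladium by the C16 hydroxyl should give 24 with retention at C16, and 20 already carries the oxygen on the required face. Steps 14 and 15 are bypassed, and the fallback makes no new compound (F0).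

2. Step 11. The Grignard reagent may deprotonate the terminal alkyne to an unreactive acetylide, the anti-addition may stay incomplete, or iodine may cleave the allylsilane during the quench. The fallback sets out from 16 and returns at 20, using a silicon tether in place of chelation to fix the C17=C18 geometry.
   - Branched-selective hydromethoxycarbonylation of the alkyne [Pd(OAc)2, 2-(diphenylphosphino)pyridine, CH3SO3H, CO, MeOH] should give methyl (3R,5Z)-3-hydroxy-6-(hydroxymethyl)-2-methylidene-8-Bic-oct-5-enoate F1.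
   - Reduction with i-Bu2AlH (CH2Cl2, −78 °C) gives (2Z,5R)-6-methylidene-2-(2-Bic-ethyl)hept-2-ene-1,5,7-triol F2.
   - TBSCl/imidazole silylates the two primary alcohols to give (2Z,5R)-1-[(tert-butyldimethylsilyl)oxy]-6-{[(tert-butyldimethylsilyl)oxy]methyl}-2-(2-Bic-ethyl)hepta-2,6-dien-5-ol F3.
   - Chloro(dimethyl)vinylsilane/Et3N gives the C16 ethenyldimethylsilyl ether of F3, F4.
   - Ring-closing metathesis with the second-generation Grubbs catalyst (CH2Cl2, 40 °C) gives (5R)-4-{[(tert-butyldimethylsilyl)oxy]methyl}-5-[(2Z)-3-{[(tert-butyldimethylsilyl)oxy]methyl}-5-Bic-pent-2-en-1-yl]-2,2-dimethyl-2,5-dihydro-1,2-oxasilole F5, whose ring forces silicon cis to C16.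
   - Iododesilylation with N-iodosuccinimide in (CF3)2CHOH (retention), then mild hydrolysis of the O–Si bond, gives 20.

3. Step 9. The basic ylide may enolise ketone 7 instead of adding to it, and Z-control at the trisubstituted alkene may be incomplete. The fallback sets out from 4 and 12 and returns at 16, swapping the roles of the partners in a Still–Gennari olefination.
   - Alkylation of methyl 2-[bis(2,2,2-trifluoroethoxy)phosphoryl]acetate with 4 (NaH, DMF) gives methyl 2-[bis(2,2,2-trifluoroethoxy)phosphoryl]-4-Bic-butanoate F6.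
   - Kornblum oxidation of 12 (AgBF4, DMSO, rt; then Et3N) gives (3R)-3-[(tert-butyldimethylsilyl)oxy]-5-(trimethylsilyl)pent-4-ynal F7.
   - F6 and F7 with KN(SiMe3)2/18-crown-6 (THF, −78 °C) should give methyl (2Z,5R)-5-[(tert-butyldimethylsilyl)oxy]-2-(2-Bic-ethyl)-7-(trimethylsilyl)hept-2-en-6-ynoate F8.
   - Reduction with i-Bu2AlH gives (2Z,5R)-5-[(tert-butyldimethylsilyl)oxy]-2-(2-Bic-ethyl)-7-(trimethylsilyl)hept-2-en-6-yn-1-ol F9.
   - Bu4NF then gives 16.

Further compounds
F0 | step 15 | none | none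
F1 | step 11 | methyl (3R,5Z)-3-hydroxy-6-(hydroxymethyl)-2-methylidene-8-Bic-oct-5-enoate | CC1=C(CC/C(=C/C[C@@H](O)C(=C)C(=O)OC)CO)[C@@]2(C)CCCC(C)(C)[C@@H]2CC1
F2 | step 11 | (2Z,5R)-6-methylidene-2-(2-Bic-ethyl)hept-2-ene-1,5,7-triol | CC1=C(CC/C(=C/C[C@@H](O)C(=C)CO)CO)[C@@]2(C)CCCC(C)(C)[C@@H]2CC1
F3 | step 11 | (2Z,5R)-1-[(tert-butyldimethylsilyl)oxy]-6-{[(tert-butyldimethylsilyl)oxy]methyl}-2-(2-Bic-ethyl)hepta-2,6-dien-5-ol | CC1=C(CC/C(=C/C[C@@H](O)C(=C)CO[Si](C)(C)C(C)(C)C)CO[Si](C)(C)C(C)(C)C)[C@@]2(C)CCCC(C)(C)[C@@H]2CC1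
F4 | step 11 | C16 ethenyldimethylsilyl ether of F3 | CC1=C(CC/C(=C/C[C@@H](O[Si](C)(C)C=C)C(=C)CO[Si](C)(C)C(C)(C)C)CO[Si](C)(C)C(C)(C)C)[C@@]2(C)CCCC(C)(C)[C@@H]2CC1
F5 | step 11 | (5R)-4-{[(tert-butyldimethylsilyl)oxy]methyl}-5-[(2Z)-3-{[(tert-butyldimethylsilyl)oxy]methyl}-5-Bic-pent-2-en-1-yl]-2,2-dimethyl-2,5-dihydro-1,2-oxasilole | CC1=C(CC/C(=C/C[C@H]2O[Si](C)(C)C=C2CO[Si](C)(C)C(C)(C)C)CO[Si](C)(C)C(C)(C)C)[C@@]2(C)CCCC(C)(C)[C@@H]2CC1
F6 | step 9 | methyl 2-[bis(2,2,2-trifluoroethoxy)phosphoryl]-4-Bic-butanoate (both epimers at C2) | CC1=C(CCC(C(=O)OC)P(=O)(OCC(F)(F)F)OCC(F)(F)F)[C@@]2(C)CCCC(C)(C)[C@@H]2CC1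
F7 | step 9 | (3R)-3-[(tert-butyldimethylsilyl)oxy]-5-(trimethylsilyl)pent-4-ynal | C[Si](C)(C)C#C[C@H](O[Si](C)(C)C(C)(C)C)CC=O
F8 | step 9 | methyl (2Z,5R)-5-[(tert-butyldimethylsilyl)oxy]-2-(2-Bic-ethyl)-7-(trimethylsilyl)hept-2-en-6-ynoate | CC1=C(CC/C(=C/C[C@@H](O[Si](C)(C)C(C)(C)C)C#C[Si](C)(C)C)C(=O)OC)[C@@]2(C)CCCC(C)(C)[C@@H]2CC1
F9 | step 9 | (2Z,5R)-5-[(tert-butyldimethylsilyl)oxy]-2-(2-Bic-ethyl)-7-(trimethylsilyl)hept-2-en-6-yn-1-ol | CC1=C(CC/C(=C/C[C@@H](O[Si](C)(C)C(C)(C)C)C#C[Si](C)(C)C)CO)[C@@]2(C)CCCC(C)(C)[C@@H]2CC1
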